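**Retrosynthetic overview**
1. The C10‑OAc/C9‑OH pair comes from kinetic hydrolysis of a C9/C10 cyclic orthoacetate. The C1 and C5 angelates go on last, the C5 one with inversion.
2. The ten‑membered carbocycle and the 3,4‑oxirane are made together. An intramolecular Darzens condensation joins the C3 aldehyde to the C4 α‑bromo ketone (C3–C4 bond, then C3–O–C4).
3. In the open‑chain precursor, C6 is set by Felkin addition of a propionyl‑anion equivalent to the C6 aldehyde. C1 is set by catalyst‑controlled reduction of a C1 ynone, and the alkyne is the latent C3 aldehyde.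
4. Both chain ends come from glycol cleavage (C1–C6) of a cyclohexane made from (S)‑carvone. That ring fixes C7, C9 and C10 without any osmium chemistry near the isopropenyl group.
5. Ring order: the carvone ring is used as a stereo‑template and then opened. The 10‑ring and oxirane then close in one operation.

**Assumption:** germacrane numbering is used (ring C1–C10, isopropenyl on C7). The orthoester carbon, C6 of 6, C1/C6 of 9 and C4 of 22 are inconsequential epimer mixtures and are left undefined in the SMILES.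

**Step 1**
Reactants: 1 (S)-(+)-carvone
Product: 2 (1S,4S,6S)-1-methyl-4-(prop-1-en-2-yl)-7-oxabicyclo[4.1.0]heptan-2-one (oxirane trans to isopropenyl)
Conditions: 30% H2O2, NaOH (cat.), MeOH, 0 °C
Reagents that add atoms: hydrogen peroxide OO
Why: Weitz–Scheffer nucleophilic epoxidation touches only the enone C=C, and hydroperoxide adds anti to the isopropenyl group, which fixes C10 (O down, CH3 up).

**Step 2**
Reactants: 2 carvone epoxide
Product: 3 (2S,3R,5S)-2,3-dihydroxy-2-methyl-5-(prop-1-en-2-yl)cyclohexan-1-one (trans-diol = future C10/C9)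
Conditions: 3% aq H2SO4, THF, 0 °C → rt
Reagents that add atoms: water O
Why: In this acid-catalysed SN2-type epoxide hydrolysis, water attacks the β-carbon C9 (away from the cation-destabilising carbonyl) with inversion while C10–O is retained, giving the target C9/C10 configuration.

**Step 3**
Reactants: 3 keto diol; 4 trimethyl orthoacetate
Product: 5 cyclic methyl orthoacetate of 3 (2-methoxy-2-methyl-1,3-dioxolane on C9/C10; ketone at C1)
Conditions: 4 (3 equiv), PPTS (2 mol %), CH2Cl2, rt; Et3N quench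
Reagents that add atoms: trimethyl orthoacetate (4) COC(C)(OC)OC
Why: Transorthoesterification of the diequatorial trans-diol masks both hydroxyls against steps 4–15 and already carries the future C10 acetate.

**Step 4**
Reactants: 5 orthoester ketone
Product: 6 C6-hydroxy ketone (α-ketol; C6 epimers)
Conditions: KHMDS, THF, −78 °C; 2-(phenylsulfonyl)-3-phenyloxaziridine; sat. NH4Cl
Reagents that add atoms: 2-(phenylsulfonyl)-3-phenyloxaziridine O=S(=O)(c1ccccc1)N1OC1c1ccccc1
Why: Davis enolate hydroxylation is regiochemically unambiguous because C10 is quaternary, and the new centre is erased in step 6.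

**Step 5**
Reactants: 6 α-ketol; 7 ethynyltrimethylsilane
Product: 9 C1-(trimethylsilylethynyl) C1/C6-diol (epimers), via lithium trimethylsilylacetylide 8 (not isolated)
Conditions: 7 (2.6 equiv), n-BuLi (2.5 equiv), THF, −78 °C; add 6, −78 → −20 °C; sat. NH4Cl
Reagents that add atoms: ethynyltrimethylsilane (7) C#C[Si](C)(C)C
Why: 1,2-Addition of a slim acetylide to the hindered ketone brings in C2–C3, and the carbinol centre formed is erased in step 6.

**Step 6**
Reactants: 9 diol
Product: 10 (7R,9R,10S)-seco aldehyde–ynone (C6 aldehyde / C1 TMS-ynone / C9,C10 orthoacetate)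
Conditions: Pb(OAc)4 (1.1 equiv), pyridine, CH2Cl2, −20 °C, 20 min; used at once
Reagents that add atoms: none
Why: Criegee glycol cleavage opens the C1–C6 bond under buffered, alkene-tolerant conditions and gives two differentiated termini with C7, C9 and C10 untouched.

**Step 7**
Reactants: 10 aldehyde–ynone; 11 ethyl (Z)-prop-1-enyl ether (from the commercial Z/E mixture); 12 (R)-2-methylbutanoic acid
Product: 16 (6S,7R,9R,10S)-C6 (R)-2-methylbutanoate bearing the (Z)-C5 ethyl enol ether (C1 TMS-ynone intact), via 1-ethoxypropenyllithium 13 (not isolated), via (R)-2-methylbutanoyl chloride 14 (not isolated), via C6 lithium alkoxide 15 (not isolated)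
Conditions: 11 (3 equiv), t-BuLi (1.1 equiv), THF, −78 → 0 °C; 10, −95 °C; then 14 (from 12 + 1-chloro-N,N,2-trimethylpropenylamine, CH2Cl2, cannulated), −78 → 0 °C; NaHCO3 work-up
Reagents that add atoms: ethyl (Z)-prop-1-enyl ether (11) C/C=C\OCC; (R)-2-methylbutanoic acid (12) CC[C@@H](C)C(=O)O
Why: The α-lithiated enol ether (acyl-anion equivalent) adds to the aldehyde far faster than to the neopentyl, silyl-capped ynone, Felkin–Anh attack anti to the isopropenyl group sets 6S, and the alkoxide is acylated in situ.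

**Step 8**
Reactants: 16 ynone
Product: 18 (1S)-propargylic alcohol with terminal alkyne, via TMS-propargylic alcohol 17 (not isolated)
Conditions: Ru[(R,R)-TsDPEN](p-cymene) (5 mol %), i-PrOH, rt; then MeOH, K2CO3 (0.2 equiv), rt
Reagents that add atoms: none
Why: Noyori–Ikariya transfer hydrogenation of the ynone is catalyst-controlled (the alkynyl group takes the aryl site, and the sense matches the Felkin preference) and sets 1S, after which mild methanolysis removes the C-silyl group.

**Step 9**
Reactants: 18 propargylic alcohol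
Product: 19 C1 triethylsilyl ether
Conditions: TESCl, imidazole, DMAP (cat.), DMF, 0 °C → rt
Reagents that add atoms: chlorotriethylsilane CC[Si](Cl)(CC)CC
Why: Silylation gives a β-substituent that leaves far less readily than an ester when the C3 aldehyde later meets base.

**Step 10**
Reactants: 19 alkyne
Product: 21 C3 aldehyde (β-silyloxy aldehyde), via alkenyl(dicyclohexyl)borane 20 (not isolated)
Conditions: Cy2BH (1.15 equiv), THF, 0 °C; then pH 7 buffer, 30% H2O2, 0 °C
Reagents that add atoms: hydrogen peroxide OO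
Why: Brown anti-Markovnikov hydroboration–oxidation with a bulky dialkylborane takes the terminal alkyne much faster than the 1,1-disubstituted alkene or the hindered enol ether.

**Step 11**
Reactants: 21 enol ether aldehyde
Product: 22 C4-bromo C5-ketone C3-aldehyde (C4 epimers)
Conditions: NBS (1.05 equiv), NaHCO3, THF–H2O 10:1, −20 °C
Reagents that add atoms: N-bromosuccinimide O=C1CCC(=O)N1Br; water O
Why: Electrophilic bromination and hydrolysis of the enol ether, by far the most electron-rich π-bond present, places bromine regiospecifically on C4 without enolising toward C6.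

**Step 12**
Reactants: 22 bromo keto aldehyde
Product: 24 (1S,3S,4S,6S,7R,9R,10S)-3,4-epoxygermacr-11-en-5-one (C1 OTES / C6 2-methylbutanoate / C9,C10 orthoacetate), via ring-closed lithium bromohydrinate 23 (not isolated)
Conditions: LiOt-Bu (1.3 equiv), THF–t-BuOH 20:1; 22 added by syringe pump over 12 h (final 1 mM), −10 °C → rt
Reagents that add atoms: none
Why: Proposed new method: a macrocyclising Darzens condensation in which t-BuOH-shuttled reversible enolisation funnels to the acidified C4–H, the Li-chelated bromo-enolate adds reversibly to the C3 aldehyde (10-ring closure, 1,3-anti to the C1 silyloxy group by the Evans polar model, giving 3S), and only the aldolate with C3–O⁻ antiperiplanar to C4–Br and with C2/C5 cis collapses irreversibly by SN2 to the less strained cis-fused oxirane (4S), so the unfavourable medium-ring aldol equilibrium is drained; the closest known reaction types are intermolecular Darzens reactions of α-halo ketones, intramolecular epoxy-annulations to 5–7-membered rings and carbanion closures of germacrane 10-rings.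

**Step 13**
Reactants: 24 epoxy ketone
Product: 25 (5R)-alcohol (cis/erythro epoxy alcohol)
Conditions: Zn(BH4)2, Et2O, −30 °C; sat. NH4Cl
Reagents that add atoms: none
Why: In this chelation-controlled reduction of an α,β-epoxy ketone, Zn bridges the carbonyl and oxirane oxygens and hydride arrives from the ring periphery anti to C3, giving reliably the erythro 5R epimer that step 14 is designed to invert.

**Step 14**
Reactants: 25 (5R)-alcohol; 26 angelic acid
Product: 27 (5S)-angelate (C1 OTES retained)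
Conditions: 26, PPh3, DIAD, toluene, 0 °C → rt
Reagents that add atoms: angelic acid (26) C/C=C(/C)C(=O)O
Why: The Mitsunobu reaction displaces the oxyphosphonium by angelate with SN2 inversion (5R → 5S, the usual erythro → threo correction of 2,3-epoxy alcohols) and installs the ester without activating the isomerisation-prone acyl group.

**Step 15**
Reactants: 27 mono-angelate; 28 angelic anhydride
Product: 30 1,5-bis-angelate orthoacetate, via C1 ammonium alkoxide 29 (not isolated)
Conditions: 28 (4 equiv), TBAF (1.2 equiv), THF, 0 °C → rt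
Reagents that add atoms: angelic anhydride (28) C/C=C(/C)C(=O)OC(=O)/C(C)=C\C
Why: In this fluoride-triggered desilylative acylation, the C1 alkoxide (configuration retained, no vicinal ester to migrate) is trapped at once by the anhydride, a stereoconservative way to make angelates.

**Step 16**
Reactants: 30 orthoacetate
Product: 31 target CNP0197637.1
Conditions: AcOH–THF–H2O, 0 °C, about 15 min; NaHCO3 quench
Reagents that add atoms: water O
Why: In this kinetic hydrolysis of a cyclic orthoester through the dioxolan-2-ylium/hemiorthoester, the less hindered secondary oxygen leaves, so the acetate stays on tertiary C10 and C9–OH is freed under conditions too mild to open the oxirane.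

**Compound list**
1 | (S)-(+)-carvone | C=C(C)[C@H]1CC=C(C)C(=O)C1 | starting material
2 | (1S,4S,6S)-carvone epoxide | C=C(C)[C@H]1C[C@@H]2O[C@]2(C)C(=O)C1 | intermediate
3 | (2S,3R,5S)-2,3-dihydroxy-2-methyl-5-isopropenylcyclohexanone | C=C(C)[C@H]1C[C@@H](O)[C@](C)(O)C(=O)C1 | intermediate
4 | trimethyl orthoacetate | COC(C)(OC)OC | starting material
5 | C9/C10 cyclic methyl orthoacetate ketone | C=C(C)[C@H]1C[C@H]2OC(C)(OC)O[C@]2(C)C(=O)C1 | intermediate
6 | C6-hydroxy ketone | C=C(C)[C@H]1C[C@H]2OC(C)(OC)O[C@]2(C)C(=O)C1O | intermediate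
7 | ethynyltrimethylsilane | C#C[Si](C)(C)C | starting material
8 | lithium trimethylsilylacetylide | [Li]C#C[Si](C)(C)C | intermediate
9 | C1-(TMS-ethynyl) C1/C6-diol | C=C(C)[C@H]1C[C@H]2OC(C)(OC)O[C@]2(C)C(O)(C#C[Si](C)(C)C)C1O | intermediate
10 | seco C6 aldehyde / C1 TMS-ynone | C=C(C)[C@H](C=O)C[C@H]1OC(C)(OC)O[C@]1(C)C(=O)C#C[Si](C)(C)C | intermediate
11 | ethyl (Z)-prop-1-enyl ether | C/C=C\OCC | starting material
12 | (R)-2-methylbutanoic acid | CC[C@@H](C)C(=O)O | starting material
13 | (Z)-1-ethoxyprop-1-enyllithium | C/C=C(/[Li])OCC | intermediate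
14 | (R)-2-methylbutanoyl chloride | CC[C@@H](C)C(=O)Cl | intermediate
15 | C6 lithium alkoxide | C=C(C)[C@H]([C@H](O[Li])/C(OCC)=C/C)C[C@H]1OC(C)(OC)O[C@]1(C)C(=O)C#C[Si](C)(C)C | intermediate
16 | C6 ester / C5 enol ether / C1 TMS-ynone | C=C(C)[C@H]([C@H](OC(=O)[C@H](C)CC)/C(OCC)=C/C)C[C@H]1OC(C)(OC)O[C@]1(C)C(=O)C#C[Si](C)(C)C | intermediate
17 | (1S)-TMS-propargylic alcohol | C=C(C)[C@H]([C@H](OC(=O)[C@H](C)CC)/C(OCC)=C/C)C[C@H]1OC(C)(OC)O[C@]1(C)[C@@H](O)C#C[Si](C)(C)C | intermediate
18 | (1S)-propargylic alcohol, terminal alkyne | C=C(C)[C@H]([C@H](OC(=O)[C@H](C)CC)/C(OCC)=C/C)C[C@H]1OC(C)(OC)O[C@]1(C)[C@@H](O)C#C | intermediate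
19 | C1 TES ether | C=C(C)[C@H]([C@H](OC(=O)[C@H](C)CC)/C(OCC)=C/C)C[C@H]1OC(C)(OC)O[C@]1(C)[C@@H](O[Si](CC)(CC)CC)C#C | intermediate
20 | (E)-alkenyl(dicyclohexyl)borane | C=C(C)[C@H]([C@H](OC(=O)[C@H](C)CC)/C(OCC)=C/C)C[C@H]1OC(C)(OC)O[C@]1(C)[C@@H](O[Si](CC)(CC)CC)/C=C/B(C2CCCCC2)C2CCCCC2 | intermediate
21 | C3 aldehyde | C=C(C)[C@H]([C@H](OC(=O)[C@H](C)CC)/C(OCC)=C/C)C[C@H]1OC(C)(OC)O[C@]1(C)[C@@H](O[Si](CC)(CC)CC)CC=O | intermediate
22 | C4-bromo C5-ketone C3-aldehyde | C=C(C)[C@H]([C@H](OC(=O)[C@H](C)CC)C(=O)C(C)Br)C[C@H]1OC(C)(OC)O[C@]1(C)[C@@H](O[Si](CC)(CC)CC)CC=O | intermediate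
23 | ring-closed lithium bromohydrinate | C=C(C)[C@H]1C[C@H]2OC(C)(OC)O[C@]2(C)[C@@H](O[Si](CC)(CC)CC)C[C@H](O[Li])[C@@](C)(Br)C(=O)[C@H]1OC(=O)[C@H](C)CC | intermediate
24 | 3,4-epoxygermacr-11-en-5-one | C=C(C)[C@H]1C[C@H]2OC(C)(OC)O[C@]2(C)[C@@H](O[Si](CC)(CC)CC)C[C@@H]3O[C@]3(C)C(=O)[C@H]1OC(=O)[C@H](C)CC | intermediate
25 | (5R)-epoxy alcohol | C=C(C)[C@H]1C[C@H]2OC(C)(OC)O[C@]2(C)[C@@H](O[Si](CC)(CC)CC)C[C@@H]3O[C@]3(C)[C@H](O)[C@H]1OC(=O)[C@H](C)CC | intermediate
26 | angelic acid | C/C=C(/C)C(=O)O | starting material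
27 | (5S)-angelate, C1 OTES | C=C(C)[C@H]1C[C@H]2OC(C)(OC)O[C@]2(C)[C@@H](O[Si](CC)(CC)CC)C[C@@H]3O[C@]3(C)[C@@H](OC(=O)/C(C)=C\C)[C@H]1OC(=O)[C@H](C)CC | intermediate
28 | angelic anhydride | C/C=C(/C)C(=O)OC(=O)/C(C)=C\C | starting material
29 | C1 tetrabutylammonium alkoxide | C=C(C)[C@H]1C[C@H]2OC(C)(OC)O[C@]2(C)[C@@H]([O-])C[C@@H]3O[C@]3(C)[C@@H](OC(=O)/C(C)=C\C)[C@H]1OC(=O)[C@H](C)CC.CCCC[N+](CCCC)(CCCC)CCCC | intermediate
30 | 1,5-bis-angelate orthoacetate | C=C(C)[C@H]1C[C@H]2OC(C)(OC)O[C@]2(C)[C@@H](OC(=O)/C(C)=C\C)C[C@@H]3O[C@]3(C)[C@@H](OC(=O)/C(C)=C\C)[C@H]1OC(=O)[C@H](C)CC | intermediate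
31 | (1S,3S,4S,5S,6S,7R,9R,10S)-10-acetoxy-1,5-bis(angeloyloxy)-3,4-epoxy-9-hydroxy-6-[(2R)-2-methylbutanoyloxy]germacr-11-ene | C=C(C)[C@H]1C[C@@H](O)[C@](C)(OC(C)=O)[C@@H](OC(=O)/C(C)=C\C)C[C@@H]2O[C@]2(C)[C@@H](OC(=O)/C(C)=C\C)[C@H]1OC(=O)[C@H](C)CC | target

**Total step count:** 16. **Longest linear sequence:** 16 (from (S)-carvone).

**Three steps most likely to fail**

**Step 12 (macro-Darzens).**
- The dangers are E1cB loss of the C1 silyloxy group, enolisation at C6 (epimerisation or Favorskii) and oligomerisation.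
- The fallback sets out from 22 and replaces base by a neutral, metal-templated closure.
- A CrCl2/LiI intramolecular Reformatsky reaction at high dilution gives the ring-closed β-hydroxy ketone F1.
- Burgess dehydration gives the ring (3Z)-enone F2.
- Peripheral Weitz–Scheffer epoxidation (TBHP, DBU) comes back to the route at 24.

**Step 14 (Mitsunobu at a neopentyl-type carbinol).**
- The C6 ester can take part as a neighbouring group and scramble the acyl positions.
- The fallback sets out from 22 and passes through the enone F2 of the first fallback.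
- It sets C5 before the oxirane: CBS reduction gives the (5R)-allylic alcohol F3.
- m-CPBA then gives the trans-epoxy alcohol F4, since medium-ring Z-allylic alcohols are epoxidised to the trans epoxy alcohols.
- Acylation with the 2,4,6-trichlorobenzoyl mixed anhydride of angelic acid in toluene at 80 °C comes back to the route at 27.

**Step 16 (regiochemistry of orthoester opening, or acetyl drift to C9).**
- The fallback sets out from 30 and accepts the thermodynamic outcome, the 9-O-acetyl-10-hydroxy isomer F5.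
- The tertiary alcohol is forced on with Ac2O/DMAP/Et3N to give the 9,10-diacetate F6.
- The exposed secondary acetate is then removed selectively with Mg(OMe)2 in MeOH at 0 °C. The tertiary acetate, the conjugated angelates and the branched butanoate are all slower. This comes back to the route at 31.

**Further compounds**
F1 | step 12 | ring-closed β-hydroxy ketone (C3/C4 epimers) | C=C(C)[C@H]1C[C@H]2OC(C)(OC)O[C@]2(C)[C@@H](O[Si](CC)(CC)CC)CC(O)C(C)C(=O)[C@H]1OC(=O)[C@H](C)CC
F2 | step 12 | (3Z)-germacra-3,11-dien-5-one | C=C(C)[C@H]1C[C@H]2OC(C)(OC)O[C@]2(C)[C@@H](O[Si](CC)(CC)CC)C/C=C(/C)C(=O)[C@H]1OC(=O)[C@H](C)CC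
F3 | step 14 | (5R)-allylic alcohol | C=C(C)[C@H]1C[C@H]2OC(C)(OC)O[C@]2(C)[C@@H](O[Si](CC)(CC)CC)C/C=C(/C)[C@@H](O)[C@H]1OC(=O)[C@H](C)CC
F4 | step 14 | (3S,4R,5S)-trans-epoxy alcohol | C=C(C)[C@H]1C[C@H]2OC(C)(OC)O[C@]2(C)[C@@H](O[Si](CC)(CC)CC)C[C@@H]3O[C@]3(C)[C@@H](O)[C@H]1OC(=O)[C@H](C)CC
F5 | step 16 | 9-O-acetyl-10-hydroxy isomer | C=C(C)[C@H]1C[C@@H](OC(C)=O)[C@](C)(O)[C@@H](OC(=O)/C(C)=C\C)C[C@@H]2O[C@]2(C)[C@@H](OC(=O)/C(C)=C\C)[C@H]1OC(=O)[C@H](C)CC
F6 | step 16 | 9,10-diacetate | C=C(C)[C@H]1C[C@@H](OC(C)=O)[C@](C)(OC(C)=O)[C@@H](OC(=O)/C(C)=C\C)C[C@@H]2O[C@]2(C)[C@@H](OC(=O)/C(C)=C\C)[C@H]1OC(=O)[C@H](C)CC
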